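(Readings and results are calculated with constants of no real substance; noise was put on by code.)

Open a ledger on initiator, taken here as the limiting reagent, and let the readings fill it.

common to all: initiator 2.2 mol%
- north: free monomer 0.034 M (fed, over 4.0 min); transfer agent 0.015 M; run made earlier; the fed solution adds 0.20 times the starting volume
- north-east: free monomer 0.075 M (fed, over 4.0 min); transfer agent 0.015 M; run made earlier; the fed solution adds 0.20 times the starting volume
- flask: free monomer 0.050 M (fed, over 4.0 min); transfer agent 0.0150 M; the fed solution adds 0.20 times the starting volume; time 6.0 h

- north (time / h: monomer in chains / %, free monomer / %): 0.250: 7.3, 90.0; 0.500: 12.8, 82.3; 1.00: 15.4, 75.4; 2.00: 16.7, 70.3; 4.00: 15.1, 54.4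
- north-east (time / h: monomer in chains / %, free monomer / %): 0.333: 20.5, 76.7; 0.833: 27.0, 66.7; 1.50: 26.2, 61.5; 2.50: 27.7, 56.7; 4.00: 26.2, 47.5

(standard deviation of a reading: 1 percentage point)

- amounts are per litre of the starting volume; all of the dose is in the solution fed
- the average divides the monomer in chains by the number of chains begun, living and dead together
- steps that have been proposed: free monomer + initiator -> living end + monomer in chains; free monomer + living end -> monomer in chains + living end; living end + transfer agent -> dead chain; 2 initiator -> spent initiator A; free monomer -> uncatalysed product; living end -> dead end B
- the earlier runs do not show the number of chains; that part of a forecast is a guess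

* average number of monomer units in a chain (chains begun, living or dead) at 6.0 h
* part of the free monomer that has reacted at 6.0 h

Each initiator that meets free monomer begins a chain, and a pair that meets each other goes to spent initiator A. The readings do not show that split, so this reckoning assumes that the loading of 2.2 mol% is booked to chains. A chain stays counted when its living end becomes a dead chain or dead end B. The average chain is then read as the plateau of monomer in chains over the loading, with the scatter of the readings: 15.7% gives 7.15 units in the north run, and 26.8% gives 12.2 in the north-east run.

With free monomer taken as steady and transfer agent held at one charge, a living end grows in proportion to free monomer and dies first-order. Integrating its falling rate gives one unit plus growth over death. The two runs, averaged, give 165 L mol⁻¹: the chain gain, units beyond the first per mole per litre of free monomer charged.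

For this flask the gain gives 9.25 units, so this reckoning books a share of 20.3% to chains. The remainder falls at about 0.116 h⁻¹ as read from the late readings, which makes 60.2% reacted.

The forecast differs on chain length, giving 15 and 56% and saying of the former “This part is a guess”. The flask gives 9.51 and 59.2%.

    free monomer + initiator → living end + monomer in chains (k = 0.230 L mol⁻¹ s⁻¹)
    free monomer + living end → monomer in chains + living end, rate k2*[living end]*[free monomer] (k = 0.287 L mol⁻¹ s⁻¹)
    living end + transfer agent → dead chain (kL = 0.0662 L mol⁻¹ s⁻¹)
    2 initiator → spent initiator A (k = 0.157 L mol⁻¹ s⁻¹)
    free monomer → uncatalysed product (k = 3.10 × 10⁻⁵ s⁻¹)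
    living end → dead end B (k = 3.73 × 10⁻⁴ s⁻¹)

At 2.49 h the half-life of free monomer in this flask by the path into chains is 860 d, far longer than the 6.2 h by the path to uncatalysed product. Between 3.00 h and 6.00 h monomer in chains in this flask stands at 20.0% while uncatalysed product goes from 22.9% to 39.1%. For a neighbour flask with 0.085 M of free monomer and the loading held, the chain gain gives 15.0 units; that neighbour gives 14.5.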